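**Retrosynthetic overview**

Ring numbering of the target: C-1 (OAc), C-2 (CMe2), C-3 (side chain), C-4 (=CH2), C-5, C-6.
- Enabling feature: C-1 and C-4 sit 1,4 on the cyclohexane with the quaternary C-2 between C-1 and C-3. With C-4=CH2 read as a ketone and the C-1 acetate as the Baeyer–Villiger product of an acetyl group, the ring is a 4-acetylcyclohexanone, the retron of a Diels–Alder reaction between a 2-silyloxydiene (C-3, C-4, C-5, C-6) and mesityl oxide (C-1, C-2, both methyls and both acetate carbons).
- Key disconnections: C-2–C-3 and C-6–C-1 (enantioselective Diels–Alder, sets both stereocentres); C-1–acyl to C-1–O (Baeyer–Villiger, retention); C-4=O to C-4=CH2; side chain CH2–C(Me)= bond (Negishi coupling with an (E)-alkenyl iodide made from farnesyl bromide).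
- Ring formation: the single ring is closed in step 4; the polyene is attached last, so the acid, hydrogenation and peracid steps never meet it.

Key step: step 4

Remark: the antipode of the phosphoramide catalyst that delivers the (1S,5S) adduct 7 is to be fixed in a first small-scale experiment, and farnesyl bromide is taken as the commercial (2E,6E) isomer.

**Step 1**
Reactants: 1 4-chlorobutanoyl chloride
Product: 2 4-chloro-N-methoxy-N-methylbutanamide
Conditions: MeNH(OMe)·HCl, pyridine, CH2Cl2, 0 °C to rt
Reagents that add atoms: N,O-dimethylhydroxylamine hydrochloride, CNOC.Cl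
Why: N-acylation of the hydroxylamine by the acid chloride gives the amide for a Weinreb ketone synthesis, the primary alkyl chloride being inert under these conditions.

**Step 2**
Reactants: 2 4-chloro-N-methoxy-N-methylbutanamide
Product: 4 6-chlorohex-1-en-3-one, via bromomagnesium hemiaminal 3 (not isolated)
Conditions: CH2=CHMgBr, THF, −78 to −20 °C; inverse quench into cold 1 M HCl
Reagents that add atoms: vinylmagnesium bromide, C=C[Mg]Br
Why: Weinreb ketone synthesis, in which the chelated tetrahedral intermediate prevents over-addition and the acidic inverse quench keeps the liberated amine from adding to the vinyl ketone.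

**Step 3**
Reactants: 4 6-chlorohex-1-en-3-one
Product: 5 {[(3Z)-6-chlorohexa-1,3-dien-3-yl]oxy}tri(propan-2-yl)silane
Conditions: iPr3SiOTf, Et3N, CH2Cl2, −20 to 0 °C; filtration through basic alumina
Reagents that add atoms: triisopropylsilyl trifluoromethanesulfonate, CC(C)[Si](OS(=O)(=O)C(F)(F)F)(C(C)C)C(C)C
Why: Soft enolisation (silyl triflate and tertiary amine) at the only enolisable position should give the cross-conjugated 2-silyloxydiene mainly as the Z enol ether, which places the chloroethyl chain on the outside of the s-cis diene.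

**Step 4**
Reactants: 5 {[(3Z)-6-chlorohexa-1,3-dien-3-yl]oxy}tri(propan-2-yl)silane; 6 4-methylpent-3-en-2-one (mesityl oxide)
Product: 7 1-[(1S,5S)-5-(2-chloroethyl)-6,6-dimethyl-4-{[tri(propan-2-yl)silyl]oxy}cyclohex-3-en-1-yl]ethan-1-one (acetyl and chloroethyl cis)
Conditions: 5 (1.5–2 equiv), chiral 3,3'-bis(2,4,6-triisopropylphenyl)-BINOL N-triflylphosphoramide (10 mol %), toluene, −78 to −40 °C
Reagents that add atoms: none
Why: Proposed new method: the strong chiral Brønsted acid (or its N-silyl form after silyl transfer from 5) activates the carbonyl of mesityl oxide, whose gem-dimethyl β-carbon (future C-2) is attacked by the silyloxy-substituted diene terminus (future C-3) while its α-carbon (future C-1) bonds to the vinyl terminus (future C-6), a strongly asynchronous Diels–Alder reaction that may run as a Mukaiyama–Michael addition followed by ring closure inside the chiral ion pair. The closest known reactions are the chiral N-triflylphosphoramide-catalysed Diels–Alder reaction of 1-substituted 2-silyloxydienes with ethyl vinyl ketone and the AlBr3/AlMe3-promoted Diels–Alder reaction of hindered 2-silyloxydienes with β,β-disubstituted enones; the enantioselective version on a β,β-dimethyl enone has not been shown. The six-membered ring closes by (4+2) cycloaddition through an endo transition state (in the stepwise limit, a 6-endo-trig attack of the ketone enol on the silyloxyallyl cation). The relative configuration of C-1 and C-3 follows from the Z diene geometry (chloroethyl outside) combined with the endo acetyl group, which places the two cis, and the absolute configuration follows from the binaphthyl pocket of the catalyst shielding one face of the activated s-cis enone. The step needs regioselectivity (secured by the 2-silyloxy group, which makes C-3 the only nucleophilic terminus and pairs it with the enone β-carbon), endo selectivity and enantioselectivity (tight ion pair at low temperature). Any E isomer of 5 cannot reach the s-cis conformation and should be left unreacted.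

**Step 5**
Reactants: 7 1-[(1S,5S)-5-(2-chloroethyl)-6,6-dimethyl-4-{[tri(propan-2-yl)silyl]oxy}cyclohex-3-en-1-yl]ethan-1-one
Product: 8 1-[(1S,3S)-3-(2-chloroethyl)-2,2-dimethyl-4-{[tri(propan-2-yl)silyl]oxy}cyclohexyl]ethan-1-one (C-4 epimers)
Conditions: H2 (5 bar), Pd/C (10 % Pd on carbon), trace K2CO3, EtOAc, rt
Reagents that add atoms: none
Why: Heterogeneous hydrogenation of the silyl enol ether C=C, the only alkene present, turns the masked C-4 ketone into a peracid-stable silyl ether without touching the methyl ketone, the alkyl chloride or the two stereocentres; the new C-4 centre is uncontrolled and is erased in step 8.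

**Step 6**
Reactants: 8 1-[(1S,3S)-3-(2-chloroethyl)-2,2-dimethyl-4-{[tri(propan-2-yl)silyl]oxy}cyclohexyl]ethan-1-one
Product: 9 (1S,3S)-3-(2-chloroethyl)-2,2-dimethyl-4-{[tri(propan-2-yl)silyl]oxy}cyclohexyl acetate (C-4 epimers)
Conditions: mCPBA, NaHCO3, CH2Cl2, rt to 35 °C, dark
Reagents that add atoms: 3-chloroperoxybenzoic acid, OOC(=O)c1cccc(Cl)c1
Why: Baeyer–Villiger oxidation in which the secondary ring carbon migrates in preference to methyl with retention, so the acetyl group becomes the acetate with the C-1 configuration unchanged (the same behaviour as a 20-oxo steroid giving its 17-acetate).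

**Step 7**
Reactants: 9 (1S,3S)-3-(2-chloroethyl)-2,2-dimethyl-4-{[tri(propan-2-yl)silyl]oxy}cyclohexyl acetate
Product: 10 (1S,3S)-3-(2-chloroethyl)-4-hydroxy-2,2-dimethylcyclohexyl acetate (C-4 epimers)
Conditions: HF (48 % aq.), MeCN, 0 °C to rt
Reagents that add atoms: none
Why: Fluoride-driven cleavage of the silyl ether under acidic conditions that leave the acetate and the alkyl chloride intact and cannot cause acyl migration (the two oxygens are 1,4).

**Step 8**
Reactants: 10 (1S,3S)-3-(2-chloroethyl)-4-hydroxy-2,2-dimethylcyclohexyl acetate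
Product: 11 (1S,3S)-3-(2-chloroethyl)-2,2-dimethyl-4-oxocyclohexyl acetate
Conditions: Dess–Martin periodinane, NaHCO3, CH2Cl2, 0 °C to rt
Reagents that add atoms: none
Why: Dess–Martin oxidation under buffered, near-neutral conditions converges both C-4 epimers to the ketone without enolising it, so the adjacent C-3 stereocentre is kept.

**Step 9**
Reactants: 11 (1S,3S)-3-(2-chloroethyl)-2,2-dimethyl-4-oxocyclohexyl acetate
Product: 12 (1S,3R)-3-(2-chloroethyl)-2,2-dimethyl-4-methylidenecyclohexyl acetate
Conditions: Zn, CH2Br2, TiCl4 (pre-formed in THF), then 11, CH2Cl2, 0 °C to rt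
Reagents that add atoms: dibromomethane, BrCBr
Why: Lombardo methylenation, whose non-basic gem-dimetallic reagent methylenates hindered, enolisable ketones without epimerising the α-stereocentre and does not attack the acetate or the alkyl chloride.

**Step 10**
Reactants: 12 (1S,3R)-3-(2-chloroethyl)-2,2-dimethyl-4-methylidenecyclohexyl acetate
Product: 13 (1S,3R)-3-(2-iodoethyl)-2,2-dimethyl-4-methylidenecyclohexyl acetate
Conditions: NaI, butan-2-one, 80 °C
Reagents that add atoms: sodium iodide, [Na+].[I-]
Why: Finkelstein halide exchange at the unhindered primary chloride, driven by precipitation of NaCl, gives the iodide needed for zinc insertion.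

**Step 11**
Reactants: 14 (2E,6E)-1-bromo-3,7,11-trimethyldodeca-2,6,10-triene (farnesyl bromide); 15 trimethyl(prop-1-yn-1-yl)silane
Product: 17 trimethyl[(5E,9E)-6,10,14-trimethylpentadeca-5,9,13-trien-1-yn-1-yl]silane, via lithiated 1-(trimethylsilyl)propyne 16 (not isolated)
Conditions: 15, n-BuLi, THF, −78 to −20 °C; then 14, −78 °C to rt
Reagents that add atoms: none
Why: SN2 alkylation of the silyl-capped propargylic anion at the primary allylic bromide, the silyl group steering reaction to the propargyl (not allenyl) position and both alkene geometries being untouched.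

**Step 12**
Reactants: 17 trimethyl[(5E,9E)-6,10,14-trimethylpentadeca-5,9,13-trien-1-yn-1-yl]silane
Product: 18 (5E,9E)-6,10,14-trimethylpentadeca-5,9,13-trien-1-yne
Conditions: K2CO3, MeOH, rt
Reagents that add atoms: none
Why: Methoxide-mediated protodesilylation of the alkynylsilane, selective for the C(sp)–Si bond.

**Step 13**
Reactants: 18 (5E,9E)-6,10,14-trimethylpentadeca-5,9,13-trien-1-yne
Product: 20 (6E,10E)-7,11,15-trimethylhexadeca-6,10,14-trien-2-yne, via lithium acetylide 19 (not isolated)
Conditions: n-BuLi, THF, −78 °C; MeI, DMPU, −78 °C to rt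
Reagents that add atoms: iodomethane, CI
Why: Deprotonation of the terminal alkyne and SN2 methylation of the acetylide gives the 2-alkyne needed for regiocontrolled hydrometalation.

**Step 14**
Reactants: 20 (6E,10E)-7,11,15-trimethylhexadeca-6,10,14-trien-2-yne
Product: 22 (2E,6E,10E)-2-iodo-7,11,15-trimethylhexadeca-2,6,10,14-tetraene, via alkenylzirconocene chloride 21 (not isolated)
Conditions: Cp2Zr(H)Cl (2.2 equiv), THF, 50 °C; then I2, 0 °C
Reagents that add atoms: iodine, II
Why: Hydrozirconation–iodination: syn addition of Zr–H, equilibration with excess reagent toward zirconium on the less hindered methyl-bearing carbon, and iodinolysis with retention should give the (E)-2-iodoalkene, while the trisubstituted alkenes do not react.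

**Step 15**
Reactants: 13 (1S,3R)-3-(2-iodoethyl)-2,2-dimethyl-4-methylidenecyclohexyl acetate; 22 (2E,6E,10E)-2-iodo-7,11,15-trimethylhexadeca-2,6,10,14-tetraene
Product: 24 (1S,3R)-2,2-dimethyl-4-methylidene-3-[(3E,7E,11E)-3,8,12,16-tetramethylheptadeca-3,7,11,15-tetraen-1-yl]cyclohexyl acetate, via alkylzinc iodide 23 (not isolated)
Conditions: 13, Zn dust (activated with BrCH2CH2Br, Me3SiCl), THF/DMA, 40 °C; then 22, Pd(PPh3)4 (5 mol %), 45 °C
Reagents that add atoms: none
Why: Zinc insertion into the primary iodide followed by Negishi coupling with the alkenyl iodide forms the C(sp3)–C(sp2) bond with retention of the E geometry, the organozinc tolerating the acetate and the exocyclic alkene.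

**Compound list**

1 | 4-chlorobutanoyl chloride | ClCCCC(Cl)=O | starting material
2 | 4-chloro-N-methoxy-N-methylbutanamide | ClCCCC(=O)N(C)OC | intermediate
3 | bromomagnesium hemiaminal (adduct of 2 and vinylmagnesium bromide) | ClCCCC(C=C)(O[Mg]Br)N(C)OC | intermediate (not isolated)
4 | 6-chlorohex-1-en-3-one | ClCCCC(=O)C=C | intermediate
5 | {[(3Z)-6-chlorohexa-1,3-dien-3-yl]oxy}tri(propan-2-yl)silane | C=C/C(O[Si](C(C)C)(C(C)C)C(C)C)=C/CCCl | intermediate
6 | 4-methylpent-3-en-2-one (mesityl oxide) | CC(=O)C=C(C)C | starting material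
7 | 1-[(1S,5S)-5-(2-chloroethyl)-6,6-dimethyl-4-{[tri(propan-2-yl)silyl]oxy}cyclohex-3-en-1-yl]ethan-1-one | CC(C)[Si](C(C)C)(C(C)C)OC1=CC[C@H](C(C)=O)C(C)(C)[C@@H]1CCCl | intermediate
8 | 1-[(1S,3S)-3-(2-chloroethyl)-2,2-dimethyl-4-{[tri(propan-2-yl)silyl]oxy}cyclohexyl]ethan-1-one (C-4 epimers) | CC(C)[Si](C(C)C)(C(C)C)OC1CC[C@H](C(C)=O)C(C)(C)[C@@H]1CCCl | intermediate
9 | (1S,3S)-3-(2-chloroethyl)-2,2-dimethyl-4-{[tri(propan-2-yl)silyl]oxy}cyclohexyl acetate (C-4 epimers) | CC(C)[Si](C(C)C)(C(C)C)OC1CC[C@H](OC(C)=O)C(C)(C)[C@@H]1CCCl | intermediate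
10 | (1S,3S)-3-(2-chloroethyl)-4-hydroxy-2,2-dimethylcyclohexyl acetate (C-4 epimers) | OC1CC[C@H](OC(C)=O)C(C)(C)[C@@H]1CCCl | intermediate
11 | (1S,3S)-3-(2-chloroethyl)-2,2-dimethyl-4-oxocyclohexyl acetate | O=C1CC[C@H](OC(C)=O)C(C)(C)[C@@H]1CCCl | intermediate
12 | (1S,3R)-3-(2-chloroethyl)-2,2-dimethyl-4-methylidenecyclohexyl acetate | C=C1CC[C@H](OC(C)=O)C(C)(C)[C@@H]1CCCl | intermediate
13 | (1S,3R)-3-(2-iodoethyl)-2,2-dimethyl-4-methylidenecyclohexyl acetate | C=C1CC[C@H](OC(C)=O)C(C)(C)[C@@H]1CCI | intermediate
14 | (2E,6E)-1-bromo-3,7,11-trimethyldodeca-2,6,10-triene (farnesyl bromide) | BrC/C=C(\C)CC/C=C(\C)CCC=C(C)C | starting material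
15 | trimethyl(prop-1-yn-1-yl)silane | CC#C[Si](C)(C)C | starting material
16 | [3-(trimethylsilyl)prop-2-yn-1-yl]lithium | [Li]CC#C[Si](C)(C)C | intermediate (not isolated)
17 | trimethyl[(5E,9E)-6,10,14-trimethylpentadeca-5,9,13-trien-1-yn-1-yl]silane | C[Si](C)(C)C#CCC/C=C(\C)CC/C=C(\C)CCC=C(C)C | intermediate
18 | (5E,9E)-6,10,14-trimethylpentadeca-5,9,13-trien-1-yne | C#CCC/C=C(\C)CC/C=C(\C)CCC=C(C)C | intermediate
19 | lithium acetylide of 18 | [Li]C#CCC/C=C(\C)CC/C=C(\C)CCC=C(C)C | intermediate (not isolated)
20 | (6E,10E)-7,11,15-trimethylhexadeca-6,10,14-trien-2-yne | CC#CCC/C=C(\C)CC/C=C(\C)CCC=C(C)C | intermediate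
21 | chlorobis(cyclopentadienyl)[(2E,6E,10E)-7,11,15-trimethylhexadeca-2,6,10,14-tetraen-2-yl]zirconium | C/C(=C\CC/C=C(\C)CC/C=C(\C)CCC=C(C)C)[Zr](Cl)(C1C=CC=C1)C1C=CC=C1 | intermediate (not isolated)
22 | (2E,6E,10E)-2-iodo-7,11,15-trimethylhexadeca-2,6,10,14-tetraene | C/C(I)=C\CC/C=C(\C)CC/C=C(\C)CCC=C(C)C | intermediate
23 | (1S,3R)-3-[2-(iodozincio)ethyl]-2,2-dimethyl-4-methylidenecyclohexyl acetate | C=C1CC[C@H](OC(C)=O)C(C)(C)[C@@H]1CC[Zn]I | intermediate (not isolated)
24 | (1S,3R)-2,2-dimethyl-4-methylidene-3-[(3E,7E,11E)-3,8,12,16-tetramethylheptadeca-3,7,11,15-tetraen-1-yl]cyclohexyl acetate (CNP0286444.1) | C=C1CC[C@H](OC(C)=O)C(C)(C)[C@@H]1CC/C(C)=C/CC/C=C(\C)CC/C=C(\C)CCC=C(C)C | target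

**Step count and risks**

Total step count: 15. Longest linear sequence: 11 steps (steps 1–10, then 15, from 4-chlorobutanoyl chloride); the alkenyl iodide branch is 4 steps (11–14).

Steps most likely to fail:

Step 4 (proposed new method). The acid catalyst may turn over poorly with the hindered, weakly electrophilic enone, so that protodesilylation of the diene outruns C–C bond formation. The sequence may also stall after the first (Mukaiyama–Michael) bond, or proceed with insufficient endo or facial selectivity. The fallback uses known chemistry and sets out from 5 and 6: the mixed Lewis acid AlBr3/AlMe3 (about 5:1, toluene/CH2Cl2, −5 °C), which is established for forcing hindered 2-silyloxydienes onto β,β-disubstituted enones, should give the racemic cis cycloadduct F1. Carried through the operations of steps 5 to 8, this gives the racemic silyl ether ketone F2, the racemic silyl ether acetate F3, the racemic hydroxy acetate F4 and the racemic keto acetate F5. F5 is resolved by preparative chromatography on a chiral stationary phase, and its (1S,3S) enantiomer is compound 11, where the route is rejoined.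

Step 5. Hydrogenation of the hindered, fully substituted enol ether may be slow, and hydrolysis of the enol ether on the catalyst surface may compete. The fallback sets out from 7 and protects C-4 as a ketal instead: aqueous HF in MeCN gives the diketone F6; 1,2-bis(trimethylsilyloxy)ethane with catalytic Me3SiOTf at −78 °C should ketalise the ring ketone in preference to the acetyl group (which is flanked by the quaternary carbon), giving the dioxolane F7; mCPBA/NaHCO3 gives the ketal acetate F8; pyridinium p-toluenesulfonate in wet acetone returns to the route at 11. This fallback depends on telling the two ketones apart, which is less certain than in the main route.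

Step 9. Methylenation of the congested ketone may be incomplete, or prolonged exposure to the Lewis-acidic reagent may enolise it and erode the C-3 configuration. The fallback sets out from 11: kinetic deprotonation at the C-5 methylene (KHMDS, THF, −78 °C) and trapping with PhNTf2 gives the enol triflate F9; Negishi coupling with Me3SiCH2ZnCl and Pd(PPh3)4 gives the allylsilane F10; protodesilylation with allylic transposition (CF3CO2H, CH2Cl2, 0 °C) delivers the exocyclic alkene and returns to the route at 12.

**Further compounds**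

F1 | step 4 | racemic 1-[(1S*,5S*)-5-(2-chloroethyl)-6,6-dimethyl-4-{[tri(propan-2-yl)silyl]oxy}cyclohex-3-en-1-yl]ethan-1-one | CC(C)[Si](C(C)C)(C(C)C)OC1=CC[C@H](C(C)=O)C(C)(C)[C@@H]1CCCl.CC(C)[Si](C(C)C)(C(C)C)OC1=CC[C@@H](C(C)=O)C(C)(C)[C@H]1CCCl
F2 | step 4 | racemic 1-[(1S*,3S*)-3-(2-chloroethyl)-2,2-dimethyl-4-{[tri(propan-2-yl)silyl]oxy}cyclohexyl]ethan-1-one (C-4 epimers) | CC(C)[Si](C(C)C)(C(C)C)OC1CC[C@H](C(C)=O)C(C)(C)[C@@H]1CCCl.CC(C)[Si](C(C)C)(C(C)C)OC1CC[C@@H](C(C)=O)C(C)(C)[C@H]1CCCl
F3 | step 4 | racemic (1S*,3S*)-3-(2-chloroethyl)-2,2-dimethyl-4-{[tri(propan-2-yl)silyl]oxy}cyclohexyl acetate (C-4 epimers) | CC(C)[Si](C(C)C)(C(C)C)OC1CC[C@H](OC(C)=O)C(C)(C)[C@@H]1CCCl.CC(C)[Si](C(C)C)(C(C)C)OC1CC[C@@H](OC(C)=O)C(C)(C)[C@H]1CCCl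
F4 | step 4 | racemic (1S*,3S*)-3-(2-chloroethyl)-4-hydroxy-2,2-dimethylcyclohexyl acetate (C-4 epimers) | OC1CC[C@H](OC(C)=O)C(C)(C)[C@@H]1CCCl.OC1CC[C@@H](OC(C)=O)C(C)(C)[C@H]1CCCl
F5 | step 4 | racemic (1S*,3S*)-3-(2-chloroethyl)-2,2-dimethyl-4-oxocyclohexyl acetate | O=C1CC[C@H](OC(C)=O)C(C)(C)[C@@H]1CCCl.O=C1CC[C@@H](OC(C)=O)C(C)(C)[C@H]1CCCl
F6 | step 5 | (2S,4S)-4-acetyl-2-(2-chloroethyl)-3,3-dimethylcyclohexan-1-one | O=C1CC[C@H](C(C)=O)C(C)(C)[C@@H]1CCCl
F7 | step 5 | 1-[(6S,8S)-6-(2-chloroethyl)-7,7-dimethyl-1,4-dioxaspiro[4.5]decan-8-yl]ethan-1-one | C12(OCCO1)CC[C@H](C(C)=O)C(C)(C)[C@@H]2CCCl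
F8 | step 5 | (6S,8S)-6-(2-chloroethyl)-7,7-dimethyl-1,4-dioxaspiro[4.5]decan-8-yl acetate | C12(OCCO1)CC[C@H](OC(C)=O)C(C)(C)[C@@H]2CCCl
F9 | step 9 | (1S,5S)-5-(2-chloroethyl)-6,6-dimethyl-4-[(trifluoromethanesulfonyl)oxy]cyclohex-3-en-1-yl acetate | O=S(=O)(OC1=CC[C@H](OC(C)=O)C(C)(C)[C@@H]1CCCl)C(F)(F)F
F10 | step 9 | (1S,5S)-5-(2-chloroethyl)-6,6-dimethyl-4-[(trimethylsilyl)methyl]cyclohex-3-en-1-yl acetate | C[Si](C)(C)CC1=CC[C@H](OC(C)=O)C(C)(C)[C@@H]1CCCl
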